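**Plan**
1. Target: epioritin-(4β→6)-oritin-(4α→6)-epioritin-4α-ol. Retrosynthetic cuts: (a) C4(top)–C6(middle), a Friedel–Crafts bond; (b) in the middle unit the 3-OH and the O1–C2 bond, so that its pyran ring (O1, C2, C3, C4, C4a, C8a) is traced back to a 2-aroyl-2,3-dihydrobenzofuran (ring O1, C3, C4, C4a, C8a, with C2 outside the ring as the ketone carbon); (c) O1–C3 and C3–C4 of that ring ([4+1] annulation of an o-quinone methide with a diazoketone); (d) C4(middle)–C6(bottom) (aryllithium plus aldehyde).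
2. Enabling feature: in ring C of the middle unit, O1 and the 3-OH sit on the neighbouring carbons C2 and C3. O1 can therefore first be bonded to C3 in an α-aryloxy ketone, be released reductively, and close again on the C2 carbonyl, turning the five-membered ring into the six-membered one.
3. Forward, monomer: one epioritin building block (Petasis chromene, hydroboration, oxidation, dynamic kinetic transfer hydrogenation) is brominated at C6 and oxidised at C4. It serves as the top-unit electrophile and, after C4 inversion and silylation, as the bottom-unit aryl bromide.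
4. Forward, assembly: bottom unit plus A-ring aldehyde gives a diaryl carbinol, then the dihydrobenzofuran, then ring expansion to the flav-2-ene, hydroboration, coupling with the top unit, hydrogenolysis and desilylation.
5. Stereochemistry: C2/C3 of the top and bottom units come from the Ru-catalysed dynamic kinetic reduction; C4 of the bottom unit from hydride attack anti to the axial 3-OH; C4 of the middle unit from the chiral phosphoric acid in the [4+1] step; C2/C3 of the middle unit from hydroboration anti to the 4-aryl group; C4 of the top unit from attack anti to its 3-OH.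

Key step: step 15

Assumption: the sense of induction of the Ru catalyst (step 6) and of the phosphoric acid (step 14) is taken as written, and the antipodal catalyst would be used if the opposite sense were found; racemates are drawn as one enantiomer.

Abbreviations: Bn = benzyl; TBS = tert-butyldimethylsilyl; PBP = 4-(benzyloxy)phenyl; BU = (2R,3S,4R)-7,8-bis(benzyloxy)-2-[4-(benzyloxy)phenyl]-3,4-bis(tert-butyldimethylsilyloxy)chroman-6-yl (the bottom-unit aryl group); oritin and epioritin = (2R,3S)- and (2R,3R)-7,8,4'-trihydroxyflavan-3-ol. Flavan numbering is used unless stated otherwise.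

**Route**

Step 1
Reactants: 1 2,3,4-trihydroxybenzaldehyde
Product: 2 3,4-bis(benzyloxy)-2-hydroxybenzaldehyde
Conditions: BnBr (2.05 equiv), K2CO3 (2 equiv), acetone, reflux
Reagents that add atoms: benzyl bromide, BrCc1ccccc1
Why: Williamson ether synthesis; the 2-OH is hydrogen-bonded to the aldehyde and is the least reactive, so two equivalents of BnBr should alkylate only the 4-OH and 3-OH.

Step 2
Reactants: 3 1-(benzyloxy)-4-ethynylbenzene
Product: 5 (E)-2-[4-(benzyloxy)phenyl]ethenylboronic acid, via catechol boronate 4 (not isolated)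
Conditions: catecholborane, THF, 70 °C; then H2O, rt
Reagents that add atoms: catecholborane, B1Oc2ccccc2O1; water, O
Why: Brown hydroboration of the terminal alkyne is syn and anti-Markovnikov, giving the (E)-alkenylboronate, which water hydrolyses to the boronic acid.

Step 3
Reactants: 2 3,4-bis(benzyloxy)-2-hydroxybenzaldehyde; 5 (E)-2-[4-(benzyloxy)phenyl]ethenylboronic acid
Product: 6 (±)-7,8-bis(benzyloxy)-2-PBP-2H-chromene
Conditions: Bn2NH (0.4 equiv), dioxane, 90 °C
Reagents that add atoms: none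
Why: Petasis borono-Mannich condensation followed by loss of the amine and oxa-6π-electrocyclisation should give the 2-aryl-2H-chromene; C2 forms as a racemate that is resolved dynamically in step 6.

Step 4
Reactants: 6 (±)-7,8-bis(benzyloxy)-2-PBP-2H-chromene
Product: 8 (±)-(2R*,3S*)-7,8-bis(benzyloxy)-2-PBP-chroman-3-ol, via alkylborane 7 (not isolated)
Conditions: BH3·THF, THF, 0 °C → rt; then NaOH, H2O2, 0 °C
Reagents that add atoms: hydrogen peroxide, OO
Why: Brown hydroboration places boron at C3 (away from the benzylic C4) on the face anti to the 2-aryl group, and oxidation with retention gives the racemic 2,3-trans alcohol.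

Step 5
Reactants: 8 (±)-(2R*,3S*)-7,8-bis(benzyloxy)-2-PBP-chroman-3-ol
Product: 9 (±)-7,8-bis(benzyloxy)-2-PBP-chroman-3-one
Conditions: Dess–Martin periodinane, CH2Cl2, 0 °C → rt
Reagents that add atoms: none
Why: Dess–Martin oxidation of the secondary alcohol; the C2 configuration need not be kept because the ketone is racemic and is equilibrated in the next step.

Step 6
Reactants: 9 (±)-7,8-bis(benzyloxy)-2-PBP-chroman-3-one
Product: 10 (2R,3R)-7,8-bis(benzyloxy)-2-PBP-chroman-3-ol (tri-O-benzylepioritin)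
Conditions: RuCl(p-cymene)[(R,R)-N-tosyl-1,2-diphenylethylenediamine] (2 mol%), HCO2H/Et3N, EtOAc, 40 °C
Reagents that add atoms: none
Why: Noyori-type asymmetric transfer hydrogenation with dynamic kinetic resolution: the acidic C2–H (α to the ketone, to O1 and to the aryl group) epimerises through the enol while the chiral Ru hydride reduces one ketone enantiomer from the face anti to the 2-aryl group, setting C3 by the catalyst and C2 by selection, in a 2,3-cis relationship.

Step 7
Reactants: 10 (2R,3R)-7,8-bis(benzyloxy)-2-PBP-chroman-3-ol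
Product: 11 (2R,3R)-7,8-bis(benzyloxy)-6-bromo-2-PBP-chroman-3-ol
Conditions: NBS, CH2Cl2, −20 °C
Reagents that add atoms: N-bromosuccinimide, O=C1CCC(=O)N1Br
Why: electrophilic aromatic bromination at C6, which is ortho to the 7-benzyloxy group and para to O1; the bromine later serves as the lithiation handle (bottom unit) and as a blocking group (top unit).

Step 8
Reactants: 11 (2R,3R)-7,8-bis(benzyloxy)-6-bromo-2-PBP-chroman-3-ol
Product: 12 (2R,3R,4S)-7,8-bis(benzyloxy)-6-bromo-2-PBP-chroman-3,4-diol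
Conditions: DDQ, CH2Cl2/H2O, rt
Reagents that add atoms: water, O
Why: DDQ benzylic oxidation: hydride abstraction from C4 gives a cation stabilised by the 7-benzyloxy group (para to C4a), and water adds anti to the axial 3-OH to give the 4β-alcohol (3,4-trans).

Step 9
Reactants: 12 (2R,3R,4S)-7,8-bis(benzyloxy)-6-bromo-2-PBP-chroman-3,4-diol
Product: 13 (2R,3S)-7,8-bis(benzyloxy)-6-bromo-3-hydroxy-2-PBP-chroman-4-one
Conditions: MnO2 (activated), CH2Cl2, rt
Reagents that add atoms: none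
Why: MnO2 oxidises the benzylic 4-OH selectively under neutral conditions, leaving the 3-OH and the 2,3-cis arrangement untouched.

Step 10
Reactants: 13 (2R,3S)-7,8-bis(benzyloxy)-6-bromo-3-hydroxy-2-PBP-chroman-4-one
Product: 14 (2R,3R,4R)-7,8-bis(benzyloxy)-6-bromo-2-PBP-chroman-3,4-diol
Conditions: NaBH4, CeCl3·7H2O, MeOH/THF, −40 °C
Reagents that add atoms: none
Why: Luche reduction: hydride attacks C4 from the β face, anti to the axial 3-OH and the 2-aryl group, setting the 4α-OH of the all-cis diol, while the buffered cold conditions should prevent C3 epimerisation.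

Step 11
Reactants: 14 (2R,3R,4R)-7,8-bis(benzyloxy)-6-bromo-2-PBP-chroman-3,4-diol
Product: 15 (2R,3S,4R)-7,8-bis(benzyloxy)-6-bromo-2-PBP-3,4-bis(tert-butyldimethylsilyloxy)chroman (BU–Br)
Conditions: TBSOTf (2.5 equiv), 2,6-lutidine, CH2Cl2, 0 °C
Reagents that add atoms: tert-butyldimethylsilyl trifluoromethanesulfonate, CC(C)(C)[Si](C)(C)OS(=O)(=O)C(F)(F)F
Why: silylation of both hydroxyls with a silyl triflate under non-acidic conditions protects the diol against the organolithium and Lewis-acid steps without touching a stereocentre.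

Step 12
Reactants: 15 BU–Br; 2 3,4-bis(benzyloxy)-2-hydroxybenzaldehyde
Product: 18 [3,4-bis(benzyloxy)-2-hydroxyphenyl](BU)methanol (carbinol epimers), via sodium phenoxide 16 (not isolated), via aryllithium 17 (not isolated)
Conditions: 15, n-BuLi, THF, −78 °C; 2, NaH, THF, 0 °C; mix at −78 → −20 °C; then H2O
Reagents that add atoms: none
Why: bromine–lithium exchange followed by 1,2-addition of the aryllithium to the aldehyde of the preformed phenoxide; the new carbinol centre forms as a mixture and is removed in step 14.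

Step 13
Reactants: 19 4-(benzyloxy)benzoyl chloride
Product: 20 1-[4-(benzyloxy)phenyl]-2-diazoethan-1-one
Conditions: Me3SiCHN2 (2 equiv), MeCN/THF, 0 °C → rt
Reagents that add atoms: (trimethylsilyl)diazomethane, C[Si](C)(C)C=[N+]=[N-]
Why: acylation of the diazo carbon by the acid chloride with loss of the silyl group, as in the first stage of the Arndt–Eistert sequence.

Step 14
Reactants: 18 [3,4-bis(benzyloxy)-2-hydroxyphenyl](BU)methanol; 20 1-[4-(benzyloxy)phenyl]-2-diazoethan-1-one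
Product: 22 [(2S,3S)-6,7-bis(benzyloxy)-3-BU-2,3-dihydrobenzofuran-2-yl](PBP)methanone (benzofuran numbering; 2,3-cis), via o-quinone methide 21 (not isolated)
Conditions: (R)-3,3'-bis(2,4,6-triisopropylphenyl)-1,1'-binaphthyl-2,2'-diyl hydrogen phosphate (10 mol%), CHCl3, 4 Å MS, 0 °C
Reagents that add atoms: none
Why: Brønsted-acid-catalysed [4+1] annulation: dehydration gives the o-quinone methide, the diazo carbon adds to its methide carbon inside the chiral phosphate hydrogen-bond/ion pair (this sets C3 of the dihydrobenzofuran, the later C4 of the middle unit), and O-alkylation with loss of N2 closes the ring cis (C2 is removed again in step 15).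

Step 15
Reactants: 22 [(2S,3S)-6,7-bis(benzyloxy)-3-BU-2,3-dihydrobenzofuran-2-yl](PBP)methanone
Product: 25 (4S)-7,8-bis(benzyloxy)-2-PBP-4-BU-4H-chromene, via keto-phenol 23 (not isolated), via hemiketal 24 (not isolated)
Conditions: SmI2 (2.2 equiv), THF/MeOH, −78 °C; then PPTS, PhMe, 4 Å MS, 40 °C
Reagents that add atoms: none
Why: Two single-electron transfers from SmI2 to the aryl ketone give the ketyl and then, with cleavage of the α C3–O1 bond, a samarium enolate and phenoxide that MeOH protonates to the δ-hydroxy ketone; its phenol O1 adds to the C2 carbonyl and the hemiketal loses water under PPTS, so that O1 has moved from C3 to C2 and the five-membered ring has grown by one carbon (C2) into the six-membered pyran ring. The closest known reaction types are the SmI2 cleavage of α-alkoxy and α-aryloxy ketones and the acid-catalysed cyclodehydration of 3-(2-hydroxyaryl)propiophenones to 2-aryl-4H-chromenes. The six-membered ring closes by 6-exo-trig addition of O1 to the ketone. No new stereocentre remains in 25 (C2 of the hemiketal is lost on dehydration), and C4 is neither α to the carbonyl nor ionisable here, so it keeps the configuration set in step 14. The step needs reduction of the α-aryloxy ketone in preference to the aryl ketone it liberates and to the benzyl and silyl ethers, which the fast fragmentation of the α-aryloxy ketyl and the limit of about two equivalents of SmI2 at −78 °C should secure. Dehydration can only give the C2=C3 enol ether, because only C3 carries hydrogens next to the hemiketal carbon.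

Step 16
Reactants: 25 (4S)-7,8-bis(benzyloxy)-2-PBP-4-BU-4H-chromene
Product: 27 (2R,3S,4S)-7,8-bis(benzyloxy)-2-PBP-4-BU-chroman-3-ol (tri-O-benzyloritin-(4α→6)-linked to the protected bottom unit), via alkylborane 26 (not isolated)
Conditions: BH3·THF, THF, 0 °C → rt; then NaOH, H2O2, 0 °C
Reagents that add atoms: hydrogen peroxide, OO
Why: Brown hydroboration of the enol ether: boron adds to C3 and hydrogen to C2, syn and from the β face anti to the pseudoaxial 4-aryl group, and oxidation with retention gives the 2,3-trans-3,4-trans alcohol, so C2 and C3 are set by substrate control from C4.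

Step 17
Reactants: 27 (2R,3S,4S)-7,8-bis(benzyloxy)-2-PBP-4-BU-chroman-3-ol; 12 (2R,3R,4S)-7,8-bis(benzyloxy)-6-bromo-2-PBP-chroman-3,4-diol (1.3 equiv)
Product: 28 6-bromo-7,8,4'-tri-O-benzylepioritin-(4β→6)-7,8,4'-tri-O-benzyloritin-(4α→6)-7,8,4'-tri-O-benzyl-3,4-bis-O-TBS-epioritin-4α-ol
Conditions: BF3·OEt2 (0.3 equiv), 4 Å MS, CH2Cl2, −78 → −30 °C
Reagents that add atoms: none
Why: Friedel–Crafts alkylation: BF3 ionises the 4-OH of 12 to the benzylic cation, which C6 of the middle unit (ortho to OBn, para to O1) attacks anti to the axial 3-OH, setting the 4β (3,4-trans) centre; the 6-bromine of 12 prevents its self-condensation.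

Step 18
Reactants: 28 protected trimer
Product: 29 epioritin-(4β→6)-oritin-(4α→6)-3,4-bis-O-TBS-epioritin-4α-ol
Conditions: H2 (1 atm), Pd(OH)2/C, Et3N, THF/MeOH, rt
Reagents that add atoms: none
Why: catalytic hydrogenolysis cleaves the nine benzyl ethers and the aryl bromide, while the silyl ethers and interflavan bonds should survive and Et3N takes up the HBr.

Step 19
Reactants: 29 epioritin-(4β→6)-oritin-(4α→6)-3,4-bis-O-TBS-epioritin-4α-ol
Product: 30 epioritin-(4β→6)-oritin-(4α→6)-epioritin-4α-ol (target)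
Conditions: HF·pyridine, pyridine, THF, 0 °C → rt, under argon
Reagents that add atoms: none
Why: fluoride-mediated desilylation under buffered conditions that should not ionise the benzylic 4-OH; no stereocentre is touched.

**Compound list**
1 | 2,3,4-trihydroxybenzaldehyde | O=Cc1ccc(O)c(O)c1O | starting material
2 | 3,4-bis(benzyloxy)-2-hydroxybenzaldehyde | O=Cc1ccc(OCc2ccccc2)c(OCc2ccccc2)c1O | intermediate
3 | 1-(benzyloxy)-4-ethynylbenzene | C#Cc1ccc(OCc2ccccc2)cc1 | starting material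
4 | 2-[(E)-2-(4-benzyloxyphenyl)ethenyl]-1,3,2-benzodioxaborole (catechol boronate) | B1(/C=C/c2ccc(OCc3ccccc3)cc2)Oc2ccccc2O1 | intermediate
5 | (E)-2-[4-(benzyloxy)phenyl]ethenylboronic acid | OB(O)/C=C/c1ccc(OCc2ccccc2)cc1 | intermediate
6 | (±)-7,8-bis(benzyloxy)-2-PBP-2H-chromene | C1=Cc2ccc(OCc3ccccc3)c(OCc3ccccc3)c2OC1c1ccc(OCc2ccccc2)cc1 | intermediate
7 | (±)-trans-7,8-bis(benzyloxy)-3-boranyl-2-PBP-chroman (alkylborane) | c1cc2c(c(OCc3ccccc3)c1OCc1ccccc1)O[C@H](c1ccc(OCc3ccccc3)cc1)[C@@H](B)C2 | intermediate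
8 | (±)-(2R*,3S*)-7,8-bis(benzyloxy)-2-PBP-chroman-3-ol (2,3-trans) | c1cc2c(c(OCc3ccccc3)c1OCc1ccccc1)O[C@H](c1ccc(OCc3ccccc3)cc1)[C@@H](O)C2 | intermediate
9 | (±)-7,8-bis(benzyloxy)-2-PBP-chroman-3-one | O=C1Cc2ccc(OCc3ccccc3)c(OCc3ccccc3)c2OC1c1ccc(OCc2ccccc2)cc1 | intermediate
10 | (2R,3R)-7,8-bis(benzyloxy)-2-PBP-chroman-3-ol (tri-O-benzylepioritin) | c1cc2c(c(OCc3ccccc3)c1OCc1ccccc1)O[C@H](c1ccc(OCc3ccccc3)cc1)[C@H](O)C2 | intermediate
11 | (2R,3R)-7,8-bis(benzyloxy)-6-bromo-2-PBP-chroman-3-ol | Brc1cc2c(c(OCc3ccccc3)c1OCc1ccccc1)O[C@H](c1ccc(OCc3ccccc3)cc1)[C@H](O)C2 | intermediate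
12 | (2R,3R,4S)-7,8-bis(benzyloxy)-6-bromo-2-PBP-chroman-3,4-diol (4β-OH) | Brc1cc2c(c(OCc3ccccc3)c1OCc1ccccc1)O[C@H](c1ccc(OCc3ccccc3)cc1)[C@H](O)[C@H]2O | intermediate
13 | (2R,3S)-7,8-bis(benzyloxy)-6-bromo-3-hydroxy-2-PBP-chroman-4-one (2,3-cis) | Brc1cc2c(c(OCc3ccccc3)c1OCc1ccccc1)O[C@H](c1ccc(OCc3ccccc3)cc1)[C@H](O)C2=O | intermediate
14 | (2R,3R,4R)-7,8-bis(benzyloxy)-6-bromo-2-PBP-chroman-3,4-diol (all-cis) | Brc1cc2c(c(OCc3ccccc3)c1OCc1ccccc1)O[C@H](c1ccc(OCc3ccccc3)cc1)[C@H](O)[C@@H]2O | intermediate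
15 | (2R,3S,4R)-7,8-bis(benzyloxy)-6-bromo-2-PBP-3,4-bis(tert-butyldimethylsilyloxy)chroman (BU–Br) | Brc1cc2c(c(OCc3ccccc3)c1OCc1ccccc1)O[C@H](c1ccc(OCc3ccccc3)cc1)[C@H](O[Si](C)(C)C(C)(C)C)[C@@H]2O[Si](C)(C)C(C)(C)C | intermediate
16 | sodium 2,3-bis(benzyloxy)-6-formylphenolate | [Na+].[O-]c1c(C=O)ccc(OCc2ccccc2)c1OCc1ccccc1 | intermediate
17 | BU–Li (6-lithio derivative of 15) | [Li]c1cc2c(c(OCc3ccccc3)c1OCc1ccccc1)O[C@H](c1ccc(OCc3ccccc3)cc1)[C@H](O[Si](C)(C)C(C)(C)C)[C@@H]2O[Si](C)(C)C(C)(C)C | intermediate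
18 | [3,4-bis(benzyloxy)-2-hydroxyphenyl](BU)methanol (carbinol epimers) | OC(c1ccc(OCc2ccccc2)c(OCc2ccccc2)c1O)c1cc2c(c(OCc3ccccc3)c1OCc1ccccc1)O[C@H](c1ccc(OCc3ccccc3)cc1)[C@H](O[Si](C)(C)C(C)(C)C)[C@@H]2O[Si](C)(C)C(C)(C)C | intermediate
19 | 4-(benzyloxy)benzoyl chloride | O=C(Cl)c1ccc(OCc2ccccc2)cc1 | starting material
20 | 1-[4-(benzyloxy)phenyl]-2-diazoethan-1-one | [N-]=[N+]=CC(=O)c1ccc(OCc2ccccc2)cc1 | intermediate
21 | 2,3-bis(benzyloxy)-6-[(BU)methylidene]cyclohexa-2,4-dien-1-one (o-quinone methide) | O=C1C(OCc2ccccc2)=C(OCc2ccccc2)C=CC1=Cc1cc2c(c(OCc3ccccc3)c1OCc1ccccc1)O[C@H](c1ccc(OCc3ccccc3)cc1)[C@H](O[Si](C)(C)C(C)(C)C)[C@@H]2O[Si](C)(C)C(C)(C)C | intermediate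
22 | [(2S,3S)-6,7-bis(benzyloxy)-3-BU-2,3-dihydrobenzofuran-2-yl](PBP)methanone (2,3-cis) | O=C(c1ccc(OCc2ccccc2)cc1)[C@H]1Oc2c(OCc3ccccc3)c(OCc3ccccc3)ccc2[C@H]1c1cc2c(c(OCc3ccccc3)c1OCc1ccccc1)O[C@H](c1ccc(OCc3ccccc3)cc1)[C@H](O[Si](C)(C)C(C)(C)C)[C@@H]2O[Si](C)(C)C(C)(C)C | intermediate
23 | (3S)-3-[3,4-bis(benzyloxy)-2-hydroxyphenyl]-1-PBP-3-BU-propan-1-one (keto-phenol) | O=C(c1ccc(OCc2ccccc2)cc1)C[C@@H](c1ccc(OCc2ccccc2)c(OCc2ccccc2)c1O)c1cc2c(c(OCc3ccccc3)c1OCc1ccccc1)O[C@H](c1ccc(OCc3ccccc3)cc1)[C@H](O[Si](C)(C)C(C)(C)C)[C@@H]2O[Si](C)(C)C(C)(C)C | intermediate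
24 | (4S)-7,8-bis(benzyloxy)-2-PBP-4-BU-chroman-2-ol (hemiketal; C2 epimers) | c1cc2c(c(OCc3ccccc3)c1OCc1ccccc1)OC(O)(c1ccc(OCc3ccccc3)cc1)C[C@@H]2c1cc2c(c(OCc3ccccc3)c1OCc1ccccc1)O[C@H](c1ccc(OCc3ccccc3)cc1)[C@H](O[Si](C)(C)C(C)(C)C)[C@@H]2O[Si](C)(C)C(C)(C)C | intermediate
25 | (4S)-7,8-bis(benzyloxy)-2-PBP-4-BU-4H-chromene (flav-2-ene; 4-aryl α) | c1cc2c(c(OCc3ccccc3)c1OCc1ccccc1)OC(c1ccc(OCc3ccccc3)cc1)=C[C@@H]2c1cc2c(c(OCc3ccccc3)c1OCc1ccccc1)O[C@H](c1ccc(OCc3ccccc3)cc1)[C@H](O[Si](C)(C)C(C)(C)C)[C@@H]2O[Si](C)(C)C(C)(C)C | intermediate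
26 | 3β-boranyl adduct of 25 (2-aryl α, 3-boron β, 4-aryl α; alkylborane) | c1cc2c(c(OCc3ccccc3)c1OCc1ccccc1)O[C@H](c1ccc(OCc3ccccc3)cc1)[C@@H](B)[C@@H]2c1cc2c(c(OCc3ccccc3)c1OCc1ccccc1)O[C@H](c1ccc(OCc3ccccc3)cc1)[C@H](O[Si](C)(C)C(C)(C)C)[C@@H]2O[Si](C)(C)C(C)(C)C | intermediate
27 | (2R,3S,4S)-7,8-bis(benzyloxy)-2-PBP-4-BU-chroman-3-ol (2,3-trans-3,4-trans; 4-aryl α) | c1cc2c(c(OCc3ccccc3)c1OCc1ccccc1)O[C@H](c1ccc(OCc3ccccc3)cc1)[C@@H](O)[C@@H]2c1cc2c(c(OCc3ccccc3)c1OCc1ccccc1)O[C@H](c1ccc(OCc3ccccc3)cc1)[C@H](O[Si](C)(C)C(C)(C)C)[C@@H]2O[Si](C)(C)C(C)(C)C | intermediate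
28 | 6-bromo-7,8,4'-tri-O-benzylepioritin-(4β→6)-7,8,4'-tri-O-benzyloritin-(4α→6)-7,8,4'-tri-O-benzyl-3,4-bis-O-TBS-epioritin-4α-ol | c1ccccc1COc1ccc([C@H]2Oc3c(cc(Br)c(OCc5ccccc5)c3OCc3ccccc3)[C@H](c3cc4c(c(OCc5ccccc5)c3OCc3ccccc3)O[C@H](c3ccc(OCc5ccccc5)cc3)[C@@H](O)[C@@H]4c3cc4c(c(OCc5ccccc5)c3OCc3ccccc3)O[C@H](c3ccc(OCc5ccccc5)cc3)[C@H](O[Si](C)(C)C(C)(C)C)[C@@H]4O[Si](C)(C)C(C)(C)C)[C@H]2O)cc1 | intermediate
29 | epioritin-(4β→6)-oritin-(4α→6)-3,4-bis-O-TBS-epioritin-4α-ol | Oc1ccc([C@H]2Oc3c(ccc(O)c3O)[C@H](c3cc4c(c(O)c3O)O[C@H](c3ccc(O)cc3)[C@@H](O)[C@@H]4c3cc4c(c(O)c3O)O[C@H](c3ccc(O)cc3)[C@H](O[Si](C)(C)C(C)(C)C)[C@@H]4O[Si](C)(C)C(C)(C)C)[C@H]2O)cc1 | intermediate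
30 | epioritin-(4β→6)-oritin-(4α→6)-epioritin-4α-ol | Oc1ccc([C@H]2Oc3c(ccc(O)c3O)[C@H](c3cc4c(c(O)c3O)O[C@H](c3ccc(O)cc3)[C@@H](O)[C@@H]4c3cc4c(c(O)c3O)O[C@H](c3ccc(O)cc3)[C@H](O)[C@@H]4O)[C@H]2O)cc1 | target

**Step count and risks**
Total: 19 steps. Longest linear sequence: 17 steps (steps 1, 3 to 12 and 14 to 19; steps 2 and 13 are side branches).

Most likely to fail:

Step 15. The liberated aryl ketone may be reduced further by SmI2, fragmentation of the ketyl may be incomplete, and the 4H-chromene may oxidise in air or disproportionate under acid during cyclodehydration. Fallback: it sets out from 18 and gives up the dihydrobenzofuran stage. The o-quinone methide is generated from 18 with the same chiral phosphoric acid and is intercepted by the silyl enol ether 1-[4-(benzyloxy)phenyl]-1-(trimethylsilyloxy)ethene F1 (from 4'-(benzyloxy)acetophenone, Me3SiOTf, Et3N) in a Mukaiyama–Michael addition. Desilylation on work-up gives keto-phenol 23 directly, with its stereocentre set by the catalyst and without any reductant. Cyclodehydration (PPTS, PhMe, 4 Å MS) then gives 25, where the fallback rejoins the route.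

Step 14. Facial selectivity at the diarylmethine carbon may be poor because the bulky chiral bottom-unit aryl group is mismatched with the catalyst; the diazoketone may be protonated and decomposed by the acid; the o-quinone methide may oligomerise. Fallback: it sets out from 15 and replaces Brønsted-acid catalysis by a Rh-catalysed conjugate addition. Bromine–lithium exchange (n-BuLi, THF, −78 °C) and quenching with 2-isopropoxy-4,4,5,5-tetramethyl-1,3,2-dioxaborolane give the BU pinacol boronate F2. 7,8-Bis(benzyloxy)coumarin F3 is made from 7,8-dihydroxycoumarin with BnBr and K2CO3. Hayashi–Miyaura addition of F2 to F3 ([Rh(acac)(C2H4)2], (R)-BINAP or its antipode as needed, dioxane/H2O, 60 °C) should give (4S)-7,8-bis(benzyloxy)-4-BU-chroman-2-one F4 with catalyst-controlled C4. Enolisation and phosphorylation (KHMDS, (PhO)2P(O)Cl, THF, −78 °C) give the ketene acetal phosphate F5. Suzuki–Miyaura coupling of F5 with 4-(benzyloxy)phenylboronic acid (Pd(PPh3)4, K3PO4, dioxane, 80 °C) gives 25, where the fallback rejoins the route.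

Step 17. The Lewis acid may also ionise the silylated benzylic C4–O bond of the bottom unit or cleave silyl ethers; attack may occur at C5 instead of C6; O-alkylation of a free 3-OH may compete. Fallback: it sets out from 12 and uses thiophilic instead of oxophilic activation. Treatment of 12 with phenylmethanethiol and a catalytic acid (AcOH, rt) should give the 4β-benzylsulfanyl derivative F6. F6 is activated with AgBF4 in THF at 0 °C in the presence of 27; these conditions are neutral and leave silyl ethers and benzylic C–O bonds alone. The coupling gives 28, where the fallback rejoins the route.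

Further compounds
F1 | step 15 | 1-[4-(benzyloxy)phenyl]-1-(trimethylsilyloxy)ethene | C=C(O[Si](C)(C)C)c1ccc(OCc2ccccc2)cc1
F2 | step 14 | 2-BU-4,4,5,5-tetramethyl-1,3,2-dioxaborolane | CC1(C)OB(OC1(C)C)c1cc2c(c(OCc3ccccc3)c1OCc1ccccc1)O[C@H](c1ccc(OCc3ccccc3)cc1)[C@H](O[Si](C)(C)C(C)(C)C)[C@@H]2O[Si](C)(C)C(C)(C)C
F3 | step 14 | 7,8-bis(benzyloxy)-2H-chromen-2-one | O=C1C=Cc2ccc(OCc3ccccc3)c(OCc3ccccc3)c2O1
F4 | step 14 | (4S)-7,8-bis(benzyloxy)-4-BU-chroman-2-one | c1cc2c(c(OCc3ccccc3)c1OCc1ccccc1)OC(=O)C[C@@H]2c1cc2c(c(OCc3ccccc3)c1OCc1ccccc1)O[C@H](c1ccc(OCc3ccccc3)cc1)[C@H](O[Si](C)(C)C(C)(C)C)[C@@H]2O[Si](C)(C)C(C)(C)C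
F5 | step 14 | (4S)-7,8-bis(benzyloxy)-4-BU-4H-chromen-2-yl diphenyl phosphate | c1cc2c(c(OCc3ccccc3)c1OCc1ccccc1)OC(OP(=O)(Oc1ccccc1)Oc1ccccc1)=C[C@@H]2c1cc2c(c(OCc3ccccc3)c1OCc1ccccc1)O[C@H](c1ccc(OCc3ccccc3)cc1)[C@H](O[Si](C)(C)C(C)(C)C)[C@@H]2O[Si](C)(C)C(C)(C)C
F6 | step 17 | (2R,3S)-7,8-bis(benzyloxy)-4β-(benzylsulfanyl)-6-bromo-2-PBP-chroman-3-ol (3,4-trans) | Brc1cc2c(c(OCc3ccccc3)c1OCc1ccccc1)O[C@H](c1ccc(OCc3ccccc3)cc1)[C@H](O)[C@H]2SCc1ccccc1
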